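## Structural features

The target is a dihydrochalcone. Ring B (4-methoxyphenyl) is joined through CH2CH2C(=O) to C1 of ring A, a phloroglucinol with free OH groups on C2, C4 and C6 and hydrogen only on C3. C5 of ring A carries the chain C1'(ring A)(ring C)–C2'(CH3)–C3'(CH3)–C4'H2–ring D, in which rings C and D are 4-hydroxyphenyl groups. C1', C2' and C3' are contiguous stereocentres (1'R,2'R,3'S). Drawn as a zigzag through ring A–C1'–C2'–C3'–C4', ring C and both methyl groups lie on the same side. The fragile parts are the oxidation-prone triphenol, the aryl ketone and anisyl methyl ether (which rule out forcing reduction or Lewis-acid dealkylation at the end), and the diarylmethine C1'–H on a phloroglucinol ring, which strong acid can ionise. The real difficulty is that the finished chain has no functional group to steer stereochemistry: C1' is stereogenic only because its two aryl groups differ, it is flanked by two ortho oxygens of ring A, and C2' and C3' are plain methyl-bearing CH centres. The key step uses the fact that two of the carbon substituents of C1', the ring C ipso carbon and C2', can both be written as CH2–C(=O) arms, so that C1' is the prochiral carbon of a 3-(ring A)pentanedioate with enantiotopic ester groups. Two further features are used: the 2,4,6-oxygenation of ring A makes C1 and C3 equivalent until the acyl group is introduced, and the C2'–CH3 and C3'–CH3 carbons can be carried as the CH2O and C=O carbons of lactones, which relay the configuration of C1' to C2' and then to C3'.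

## Logic of the disconnections

**35 ⇒ 34.** The five O–CH2Ph bonds are cut. All phenols are released in one neutral operation at the very end, so the triphenol never meets another reagent. Nothing is gained in skeleton, but every earlier step can run on robust ethers. The forward step must stop short of the aryl ketone and the methyl ether of ring B.

**34 ⇒ 31 + 32.** The bond C1(ring A)–C(=O) is cut. In 31 the two free positions of ring A are equivalent and each is activated by three alkoxy groups, so no regiocontrol is needed and the ketone formed blocks a second acylation. This removes ring B and the only carbonyl group, which could not have survived the hydride and enolate steps before it. The forward step needs an acylation mild enough for benzyl ethers and selective for ring A over rings C and D.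

**31 ⇒ 30 ⇒ 29 ⇒ 28.** Both methyl groups are traced back to C–O carbons: the C2'–CH3 carbon to the CH2O and the C3'–CH3 carbon to the C=O of a γ-butyrolactone. This turns an acyclic dimethyl problem into a trans-3,4-disubstituted five-membered ring. The forward demand is two hydride displacements at β-branched primary carbons without closure to a cyclic ether.

**28 ⇒ 25 + 26.** The bond C3'–C4' is cut. Alkylation of the lactone enolate anti to the very large C4 substituent sets C3' from C2' and brings in ring D. The forward step needs clean α-deprotonation (not at the doubly benzylic C1'–H) and high trans selectivity.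

**25 ⇒ 24 ⇒ 22 ⇒ 18 + 19.** Ring C is cut into the CH2–CHO arm of 18 and the four carbons of 19: the ipso–ortho bond (Michael addition), the bond between the aldehyde carbon and the methyl carbon of 19 (aldol condensation), and two ring hydrogens (dehydrogenation). No arylation at crowded C1' is needed, because the ipso carbon is simply the α-carbon of an aldehyde. The forward steps need an enamine addition at a β-branched aldehyde, a cyclodehydration that spares the lactone, and an aromatisation that spares benzyl ethers. The transient ring stereocentre is irrelevant.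

**18 ⇒ 17 ⇒ 15.** The aldehyde is taken back to the alcohol, and the five-membered lactone is exchanged for a six-membered one. In 15 the lactone carbonyl is the future C2'–CH3 carbon and the ring CH2CH2O unit is the future ring C arm, so one hydride reduction releases both at the right oxidation level and the tert-butyl ester recloses as the five-membered lactone. The demand is chemoselective reduction of a lactone beside a tert-butyl ester, and five- over seven-membered ring closure.

**15 ⇒ 12 + 13.** The bond C2'–C3' is cut. Alkylation of the six-membered lactone enolate anti to the C4 aryl group sets C2' from C1'; 13 supplies C3' and the future C3'–CH3 carbon. 12 has a single stereocentre. The forward step needs trans selectivity and mono-alkylation.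

**12 ⇒ 10.** The lactone C–O bond is cut and CH2O is taken back to CO2H. The two arms of 10 are told apart chemically (acid reduced, ester kept) and the result is locked in a ring. The reduction must not pass through an activated acid, which could scramble the arms via a symmetric anhydride.

**10 ⇒ 9.** No skeletal bond is cut; one ester C–O bond is re-formed in the retro sense. 9 is achiral with enantiotopic ester groups, so a chiral catalyst can create C1' by hydrolysing one of them. 9 is kept as the dimethyl ester tris(benzyl ether): benzyl is the only phenol protection here that survives hydrides, strong bases and the two acid-catalysed lactonisations and still falls in one final step. The price is a bulky, lipophilic enzyme substrate, which is met with a co-solvent and a non-enzymatic fallback.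

**9 ⇒ 8 ⇒ 7 ⇒ 3 + 2 × 4.** Both C1'–CH2 bonds are cut. The aldehyde carbon of 3 becomes C1' by Knoevenagel condensation and Michael addition of two molecules of 4, followed by retro-Claisen loss of both acetyl groups. The demand is a second addition to a hindered, electron-rich benzylidene; aldol closure to 7 acts as the sink.

**3 ⇒ 1.** The bond ring A–C1' is cut. Formylation of the threefold-symmetric 1 can give only one product.

## Other disconnections considered

**Alternative 1:** The cut runs through ring A. The siloxyalkyne A1, which already holds C1'–C3' and rings C and D, is heated with the cyclobutenone A2. Ring opening of A2 to a vinylketene, [2+2] addition to A1, a second 4π opening and a 6π closure form C5–C6 and C3–C4 and give the phenol A3.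
- In favour: the arene is assembled with unambiguous regiochemistry under neutral thermal conditions, and the crowded ring A–C1' junction arises by ring construction instead of by substitution.
- Against it here: the differentiation of the three ring A oxygens that it delivers is not needed, since the target has three free OH groups. The C2 oxygen arrives as an ethyl ether, whose cleavage needs boron halide-type reagents that would also cleave the methyl ether of ring B, so ring B would have to be attached afterwards to a largely unprotected phloroglucinol. A1 must contain all three stereocentres before the key step, with C1' both benzylic and propargylic and therefore exposed to base-induced isomerisation while the ynol ether is made. The benzannulation itself creates no stereocentre.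
- Comparison: on structure, Alternative 1 keeps the bulky ring A out of all chain-building steps and is the better plan on that point. On mechanism, a pericyclic cascade needs no catalyst–substrate fit and is more predictable than enzyme acceptance of a 2,6-disubstituted aryl diester, again a point for Alternative 1. On stereochemistry the chosen plan is better, because one catalytic event is relayed to all three centres. On step economy the two are about equal, with extra protecting-group traffic on the side of Alternative 1.

**Alternative 2:** The cut is at C1'–H and C2'–CH3. The 4-arylcoumarin A4 (Pechmann condensation, then benzylation) takes hydride at C4 from a chiral bisphosphine copper hydride, and the resulting enolate is methylated anti to the C4 aryl group to give A5.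
- In favour: the ring A–C1'–ring C framework is reached in two steps, two stereocentres are set in one operation with the trans relation enforced by the ring, and only a catalytic amount of chiral material is used.
- Against it here: the β-carbon of A4 is doubly aryl-substituted, flanked by the C5 benzyloxy group and part of an electron-rich coumarin, all of which slow hydride delivery. C-methylation of the enolate competes with simple protonation. After the key step the lactone carbonyl is C3' and must receive CH3 and CH2–ring D in an open chain, where only 1,2-induction from an epimerisable C2' or a catalyst-controlled alkene hydrogenation is available. Ring opening also frees one ring A phenol that must be protected again.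
- Comparison: up to the C1'/C2' stage Alternative 2 is clearly the shorter (about three steps against twelve to reach 25). In the source of chirality the two are equal in kind, a chiral catalyst acting on an achiral substrate, and a small-molecule copper catalyst is likely to tolerate ortho substituents better than a hydrolase pocket, a point for Alternative 2. For C3' the chosen plan is better, because a ring template controls that centre.

**Alternative 3:** The cut is at C3'–C4'. The lithium enolate of lactone A6 is alkylated by the ring D benzylic bromide (the same bromide as in step 13) anti to the C4 substituent, giving A7.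
- In favour: dependable trans selectivity, C–C bond and stereocentre formed together, and both future methyl carbons already present.
- Against it as a strategy: the step relays chirality but creates none. It presupposes A6 with C1' and C2' in place, and the obvious ways to A6 (addition of a diarylmethyl nucleophile to a butenolide, or Friedel–Crafts alkylation of a ring A ether by a lactone-bearing benzylic cation) must control an exocyclic centre for which the lactone offers little bias.
- Comparison: this alkylation does not compete with the chosen plan. It is the same reaction as step 13 (A6 is 25 and A7 is 28), so on that point the two are equal by definition. They differ in where A6 comes from: the chosen plan sets C1' first with the hydrolase and relays it through a six-membered lactone. Alternative 3 would be the better plan, by perhaps six or seven steps, if a short catalytic asymmetric route to A6 were available. With substrate control of C1' alone it is the weaker.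

Key step: step 5

Assumptions (remarks on the chemistry):
- 1, 4, 13, 19, 26 and 32 are taken as purchasable.
- Locants: ring A C1 (acyl) and C5 (chain), chain C1'–C4'. The target is 1'R,2'R,3'S. The two free positions of ring A in 31 are equivalent.
- The hydrolase is assumed to act in the sense usual for 3-arylglutarates with para substituents. The opposite sense would be absorbed at step 6.

## Route

Step 1
Reactants: 1 1,3,5-tris(benzyloxy)benzene
Product: 3 2,4,6-tris(benzyloxy)benzaldehyde, via iminium chloride 2 (not isolated)
Conditions: POCl3, DMF, 0 °C to rt; then ice–water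
Reagents that add atoms: N,N-dimethylformamide, CN(C)C=O; water, O
Why: Vilsmeier–Haack formylation; 1 is threefold symmetric and strongly activated, so only one aldehyde can form, and the iminium ion 2 deactivates the ring against a second attack while leaving benzyl ethers intact.

Step 2
Reactants: 3 2,4,6-tris(benzyloxy)benzaldehyde; 4 ethyl 3-oxobutanoate (2.2 equiv)
Product: 7 diethyl 4-hydroxy-4-methyl-6-oxo-2-[2,4,6-tris(benzyloxy)phenyl]cyclohexane-1,3-dicarboxylate, via Knoevenagel adduct 5 (not isolated), via open bis-adduct 6 (not isolated)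
Conditions: piperidine (0.2 equiv), EtOH, rt to 40 °C, several days
Reagents that add atoms: none
Why: Knoevenagel condensation followed by Michael addition of a second molecule of 4; intramolecular aldol closure of 6 to 7 drains the reversible addition to the hindered, electron-rich benzylidene. All stereocentres of 7 are destroyed in step 3, and any 6 left open converges there as well.

Step 3
Reactants: 7 diethyl 4-hydroxy-4-methyl-6-oxo-2-[2,4,6-tris(benzyloxy)phenyl]cyclohexane-1,3-dicarboxylate
Product: 8 3-[2,4,6-tris(benzyloxy)phenyl]pentanedioic acid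
Conditions: NaOH (50% aq.), EtOH, reflux; then HCl to pH 2
Reagents that add atoms: sodium hydroxide (hydroxide supplies the carboxyl OH oxygens), [Na+].[OH-]
Why: Hot concentrated hydroxide reverses the aldol, removes both acetyl groups by retro-Claisen cleavage and saponifies the esters, the classical route to 3-arylglutaric acids. Benzyl aryl ethers are inert to base.

Step 4
Reactants: 8 3-[2,4,6-tris(benzyloxy)phenyl]pentanedioic acid
Product: 9 dimethyl 3-[2,4,6-tris(benzyloxy)phenyl]pentanedioate
Conditions: CH3I, K2CO3, DMF, rt
Reagents that add atoms: iodomethane, CI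
Why: SN2 O-alkylation of the dicarboxylate avoids the acid of a Fischer esterification and gives the achiral diester whose two ester groups are enantiotopic.

Step 5
Reactants: 9 dimethyl 3-[2,4,6-tris(benzyloxy)phenyl]pentanedioate
Product: 10 (3S)-5-methoxy-5-oxo-3-[2,4,6-tris(benzyloxy)phenyl]pentanoic acid
Conditions: pig liver esterase, 0.1 M phosphate buffer pH 7.5–DMSO (4:1), 30 °C, pH-stat (1 M NaOH, 1.0 equiv); then HCl to pH 3
Reagents that add atoms: water, O
Why: The serine of the catalytic triad adds to one of the two enantiotopic ester carbonyls of 9, methanol leaves from the tetrahedral intermediate, and water hydrolyses the acyl-enzyme to release 10. The closest known reaction type is the esterase- or lipase-mediated desymmetrisation of prochiral dimethyl 3-arylglutarates. No ring is closed and no skeletal bond is formed. The single new stereocentre, C1', is controlled only by the chiral active site, which holds the aryl group in its large hydrophobic pocket so that one CH2CO2CH3 arm alone reaches the serine; the substrate itself is achiral. The step needs enantiotopic-group selectivity and mono-hydrolysis; the second is secured because 10 is a carboxylate anion at pH 7.5 and a far poorer substrate than the neutral diester, and because the titration is stopped at one equivalent of base. Benzyl ethers are inert, and the DMSO co-solvent keeps the lipophilic diester available to the enzyme. The (S) descriptor of 10 corresponds to (R) at C1' of 35, because the acid arm, lowest-ranked carbon substituent in 10, becomes ring C, which ranks second in 35. The sense of hydrolysis should follow that of para-substituted 3-arylglutarates but must be confirmed, which is why step 6 is built to accept either enantiomer.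

Step 6
Reactants: 10 (3S)-5-methoxy-5-oxo-3-[2,4,6-tris(benzyloxy)phenyl]pentanoic acid
Product: 12 (4S)-4-[2,4,6-tris(benzyloxy)phenyl]oxan-2-one, via hydroxy ester 11 (not isolated)
Conditions: BH3·SMe2, THF, 0 °C to rt; MeOH; then TsOH·H2O (cat.), toluene, 60 °C
Reagents that add atoms: none
Why: Borane reduces a carboxylic acid much faster than an ester and needs no activation of the acid, so the arms cannot scramble through a symmetric anhydride; acid-catalysed lactonisation of 11 locks the differentiation in a ring. C1' is untouched; the mirror-image half-ester would give the same lactone by LiBH4 reduction of its ester arm, so the sense of the enzyme is not critical.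

Step 7
Reactants: 12 (4S)-4-[2,4,6-tris(benzyloxy)phenyl]oxan-2-one; 13 tert-butyl bromoacetate
Product: 15 tert-butyl 2-{(3R,4S)-2-oxo-4-[2,4,6-tris(benzyloxy)phenyl]oxan-3-yl}acetate, via lithium enolate 14 (not isolated)
Conditions: LiN(SiMe3)2, THF, −78 °C; then 13, −78 to −40 °C
Reagents that add atoms: none
Why: Kinetic alkylation of a six-membered lactone enolate; the electrophile enters anti to the bulky C4 aryl group (as in enolate trapping after conjugate addition to cyclic enones), giving the trans-3,4 product and so C2' (R) from C1'. Trans is also the thermodynamic isomer, so a minor cis portion can be equilibrated with base.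

Step 8
Reactants: 15 tert-butyl 2-{(3R,4S)-2-oxo-4-[2,4,6-tris(benzyloxy)phenyl]oxan-3-yl}acetate
Product: 17 (4R)-4-{(1S)-3-hydroxy-1-[2,4,6-tris(benzyloxy)phenyl]propyl}oxolan-2-one, via diol ester 16 (not isolated)
Conditions: LiBH4, THF, 0 °C to rt; then TsOH·H2O (cat.), toluene, 60 °C
Reagents that add atoms: none
Why: LiBH4 reduces the lactone to diol 16 while the hindered tert-butyl ester survives; acid then closes the five-membered lactone (favoured over the seven-membered one) with loss of tert-butanol. The former lactone carbonyl becomes the ring CH2O (future C2'–CH3) and the hydroxyethyl arm for ring C is set free; no stereocentre is affected.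

Step 9
Reactants: 17 (4R)-4-{(1S)-3-hydroxy-1-[2,4,6-tris(benzyloxy)phenyl]propyl}oxolan-2-one
Product: 18 (3S)-3-[(3R)-5-oxooxolan-3-yl]-3-[2,4,6-tris(benzyloxy)phenyl]propanal
Conditions: Dess–Martin periodinane, CH2Cl2, rt
Reagents that add atoms: none
Why: Dess–Martin oxidation of a primary alcohol under neutral conditions; lactone and benzyl ethers are inert, and the aldehyde has no α-stereocentre to lose (C1' is β).

Step 10
Reactants: 18 (3S)-3-[(3R)-5-oxooxolan-3-yl]-3-[2,4,6-tris(benzyloxy)phenyl]propanal; 19 but-3-en-2-one
Product: 22 (4R)-4-{(S)-(4-oxocyclohex-2-en-1-yl)[2,4,6-tris(benzyloxy)phenyl]methyl}oxolan-2-one (epimers at the cyclohexenyl carbon), via keto aldehyde 20 (not isolated), via aldol 21 (not isolated)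
Conditions: 19 (2 equiv), (S)-diphenylprolinol trimethylsilyl ether (20 mol %), 4-nitrophenol (20 mol %), CH2Cl2, rt; then dibenzylammonium trifluoroacetate, toluene, 60 °C
Reagents that add atoms: none
Why: Enamine-catalysed Michael addition of the aldehyde α-carbon to 19, then amine-salt-mediated intramolecular aldol condensation (Robinson-type annulation to a 4-substituted cyclohex-2-enone); the α-carbon of 18 becomes the future ipso carbon of ring C. The new ring stereocentre forms unselectively and is erased in step 11; the weakly acidic ammonium salt avoids both hydroxide (lactone) and strong acid (ring A).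

Step 11
Reactants: 22 (4R)-4-{(S)-(4-oxocyclohex-2-en-1-yl)[2,4,6-tris(benzyloxy)phenyl]methyl}oxolan-2-one
Product: 24 (4R)-4-{(R)-(4-hydroxyphenyl)[2,4,6-tris(benzyloxy)phenyl]methyl}oxolan-2-one, via dienone 23 (not isolated)
Conditions: Pd(O2CCF3)2 (5 mol %), 2-(dimethylamino)pyridine (10 mol %), TsOH·H2O (20 mol %), O2 (1 atm), DMSO, 80 °C
Reagents that add atoms: none
Why: Aerobic palladium-catalysed dehydrogenation of a cyclohexenone: a divalent palladium enolate undergoes β-hydride elimination to dienone 23, which tautomerises to the phenol, and O2 reoxidises the zerovalent palladium. The lactone is not enolised under these conditions and benzyl ethers are not cleaved without H2.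

Step 12
Reactants: 24 (4R)-4-{(R)-(4-hydroxyphenyl)[2,4,6-tris(benzyloxy)phenyl]methyl}oxolan-2-one
Product: 25 (4R)-4-{(R)-[4-(benzyloxy)phenyl][2,4,6-tris(benzyloxy)phenyl]methyl}oxolan-2-one
Conditions: PhCH2Br, K2CO3, DMF, rt
Reagents that add atoms: benzyl bromide, BrCc1ccccc1
Why: Williamson etherification of the only free phenol; anhydrous carbonate neither opens nor enolises the lactone, and ring C now carries the same protecting group as rings A and D.

Step 13
Reactants: 25 (4R)-4-{(R)-[4-(benzyloxy)phenyl][2,4,6-tris(benzyloxy)phenyl]methyl}oxolan-2-one; 26 4-(benzyloxy)benzyl bromide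
Product: 28 (3S,4S)-3-[4-(benzyloxy)benzyl]-4-{(R)-[4-(benzyloxy)phenyl][2,4,6-tris(benzyloxy)phenyl]methyl}oxolan-2-one, via lithium enolate 27 (not isolated)
Conditions: LiN(SiMe3)2, THF, −78 °C; then 26, −78 to −20 °C
Reagents that add atoms: none
Why: Alkylation of a γ-butyrolactone enolate anti to the very large C4 substituent, the standard entry to trans-3,4-disubstituted lignan lactones; it forms C3'–C4' and sets C3' (S) from C2'. The base removes only the lactone α-proton at −78 °C, not the doubly benzylic C1'–H.

Step 14
Reactants: 28 (3S,4S)-3-[4-(benzyloxy)benzyl]-4-{(R)-[4-(benzyloxy)phenyl][2,4,6-tris(benzyloxy)phenyl]methyl}oxolan-2-one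
Product: 29 (2S,3S)-2-[4-(benzyloxy)benzyl]-3-{(R)-[4-(benzyloxy)phenyl][2,4,6-tris(benzyloxy)phenyl]methyl}butane-1,4-diol
Conditions: LiAlH4, THF, 0 °C to rt
Reagents that add atoms: none
Why: Hydride reduction of the lactone to the 1,4-diol; the two CH2OH groups are the future methyl groups, and no centre is epimerisable once the carbonyl is gone.

Step 15
Reactants: 29 (2S,3S)-2-[4-(benzyloxy)benzyl]-3-{(R)-[4-(benzyloxy)phenyl][2,4,6-tris(benzyloxy)phenyl]methyl}butane-1,4-diol
Product: 30 (2S,3S)-2-[4-(benzyloxy)benzyl]-3-{(R)-[4-(benzyloxy)phenyl][2,4,6-tris(benzyloxy)phenyl]methyl}butane-1,4-diyl dimethanesulfonate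
Conditions: CH3SO2Cl, Et3N, CH2Cl2, −20 to 0 °C
Reagents that add atoms: methanesulfonyl chloride, CS(=O)(=O)Cl
Why: Sulfene-mediated mesylation is fast at low temperature, so both hydroxyl groups are sulfonylated before a mono-mesylate can close to a tetrahydrofuran.

Step 16
Reactants: 30 (2S,3S)-2-[4-(benzyloxy)benzyl]-3-{(R)-[4-(benzyloxy)phenyl][2,4,6-tris(benzyloxy)phenyl]methyl}butane-1,4-diyl dimethanesulfonate
Product: 31 1,3,5-tris(benzyloxy)-2-{(1R,2R,3S)-1,4-bis[4-(benzyloxy)phenyl]-2,3-dimethylbutyl}benzene
Conditions: LiBEt3H, THF, 0 °C to reflux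
Reagents that add atoms: none
Why: SN2 displacement of both primary mesylates by a strongly nucleophilic hydride turns CH2OSO2CH3 into CH3; attack at carbon is favoured over attack at sulfur with this reagent. Benzyl ethers and all three stereocentres are untouched.

Step 17
Reactants: 31 1,3,5-tris(benzyloxy)-2-{(1R,2R,3S)-1,4-bis[4-(benzyloxy)phenyl]-2,3-dimethylbutyl}benzene; 32 3-(4-methoxyphenyl)propanoic acid
Product: 34 1-[2,4,6-tris(benzyloxy)-3-{(1R,2R,3S)-1,4-bis[4-(benzyloxy)phenyl]-2,3-dimethylbutyl}phenyl]-3-(4-methoxyphenyl)propan-1-one, via mixed anhydride 33 (not isolated)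
Conditions: 32 (1.5 equiv), (CF3CO)2O, CH2Cl2, 0 °C to rt
Reagents that add atoms: none
Why: Friedel–Crafts acylation by the acyl trifluoroacetate formed in the flask; the two free positions of ring A are equivalent and each is activated by three alkoxy groups, while rings C and D and the anisyl ring are far less nucleophilic. The ketone deactivates ring A against a second acylation, and no metal Lewis acid is present to strip benzyl ethers.

Step 18
Reactants: 34 1-[2,4,6-tris(benzyloxy)-3-{(1R,2R,3S)-1,4-bis[4-(benzyloxy)phenyl]-2,3-dimethylbutyl}phenyl]-3-(4-methoxyphenyl)propan-1-one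
Product: 35 1-{2,4,6-trihydroxy-3-[(1R,2R,3S)-1,4-bis(4-hydroxyphenyl)-2,3-dimethylbutyl]phenyl}-3-(4-methoxyphenyl)propan-1-one (CNP0193401.1)
Conditions: H2 (1 atm), 10% Pd/C, EtOAc–MeOH, rt
Reagents that add atoms: none
Why: Hydrogenolysis of five benzyl aryl ethers; the hydrogen-bonded aryl ketone flanked by two ortho hydroxyl groups and the methyl ether are not reduced at 1 atm and room temperature, and no stereocentre is benzylic to oxygen.

## Compound list

1 | 1,3,5-tris(benzyloxy)benzene | c1c(OCc2ccccc2)cc(OCc2ccccc2)cc1OCc1ccccc1 | starting material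
2 | N,N-dimethyl-1-[2,4,6-tris(benzyloxy)phenyl]methaniminium chloride | C[N+](C)=Cc1c(OCc2ccccc2)cc(OCc2ccccc2)cc1OCc1ccccc1.[Cl-] | intermediate (not isolated)
3 | 2,4,6-tris(benzyloxy)benzaldehyde | O=Cc1c(OCc2ccccc2)cc(OCc2ccccc2)cc1OCc1ccccc1 | intermediate
4 | ethyl 3-oxobutanoate | CCOC(=O)CC(C)=O | starting material
5 | ethyl 3-oxo-2-[2,4,6-tris(benzyloxy)benzylidene]butanoate (E/Z mixture) | CCOC(=O)C(=Cc1c(OCc2ccccc2)cc(OCc2ccccc2)cc1OCc1ccccc1)C(C)=O | intermediate (not isolated)
6 | diethyl 2,4-diacetyl-3-[2,4,6-tris(benzyloxy)phenyl]pentanedioate (stereoisomer mixture) | CCOC(=O)C(C(C)=O)C(c1c(OCc2ccccc2)cc(OCc2ccccc2)cc1OCc1ccccc1)C(C(C)=O)C(=O)OCC | intermediate (not isolated)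
7 | diethyl 4-hydroxy-4-methyl-6-oxo-2-[2,4,6-tris(benzyloxy)phenyl]cyclohexane-1,3-dicarboxylate (stereoisomer mixture) | CCOC(=O)C1C(c2c(OCc3ccccc3)cc(OCc3ccccc3)cc2OCc2ccccc2)C(C(=O)OCC)C(C)(O)CC1=O | intermediate
8 | 3-[2,4,6-tris(benzyloxy)phenyl]pentanedioic acid | OC(=O)CC(CC(=O)O)c1c(OCc2ccccc2)cc(OCc2ccccc2)cc1OCc1ccccc1 | intermediate
9 | dimethyl 3-[2,4,6-tris(benzyloxy)phenyl]pentanedioate | COC(=O)CC(CC(=O)OC)c1c(OCc2ccccc2)cc(OCc2ccccc2)cc1OCc1ccccc1 | intermediate
10 | (3S)-5-methoxy-5-oxo-3-[2,4,6-tris(benzyloxy)phenyl]pentanoic acid | C(c1ccccc1)Oc1cc(OCc2ccccc2)c([C@@H](CC(=O)O)CC(=O)OC)c(OCc2ccccc2)c1 | intermediate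
11 | methyl (3S)-5-hydroxy-3-[2,4,6-tris(benzyloxy)phenyl]pentanoate | COC(=O)C[C@H](CCO)c1c(OCc2ccccc2)cc(OCc2ccccc2)cc1OCc1ccccc1 | intermediate (not isolated)
12 | (4S)-4-[2,4,6-tris(benzyloxy)phenyl]oxan-2-one | O=C1C[C@@H](c2c(OCc3ccccc3)cc(OCc3ccccc3)cc2OCc2ccccc2)CCO1 | intermediate
13 | tert-butyl bromoacetate | CC(C)(C)OC(=O)CBr | starting material
14 | lithium (4S)-4-[2,4,6-tris(benzyloxy)phenyl]-5,6-dihydro-4H-pyran-2-olate (lithium enolate of 12) | [Li]OC1=C[C@@H](c2c(OCc3ccccc3)cc(OCc3ccccc3)cc2OCc2ccccc2)CCO1 | intermediate (not isolated)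
15 | tert-butyl 2-{(3R,4S)-2-oxo-4-[2,4,6-tris(benzyloxy)phenyl]oxan-3-yl}acetate | O=C1[C@H](CC(=O)OC(C)(C)C)[C@@H](c2c(OCc3ccccc3)cc(OCc3ccccc3)cc2OCc2ccccc2)CCO1 | intermediate
16 | tert-butyl (3R,4S)-6-hydroxy-3-(hydroxymethyl)-4-[2,4,6-tris(benzyloxy)phenyl]hexanoate | OC[C@H](CC(=O)OC(C)(C)C)[C@@H](c1c(OCc2ccccc2)cc(OCc2ccccc2)cc1OCc1ccccc1)CCO | intermediate (not isolated)
17 | (4R)-4-{(1S)-3-hydroxy-1-[2,4,6-tris(benzyloxy)phenyl]propyl}oxolan-2-one | O=C1C[C@H]([C@@H](c2c(OCc3ccccc3)cc(OCc3ccccc3)cc2OCc2ccccc2)CCO)CO1 | intermediate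
18 | (3S)-3-[(3R)-5-oxooxolan-3-yl]-3-[2,4,6-tris(benzyloxy)phenyl]propanal | O=C1C[C@H]([C@@H](c2c(OCc3ccccc3)cc(OCc3ccccc3)cc2OCc2ccccc2)CC=O)CO1 | intermediate
19 | but-3-en-2-one | CC(=O)C=C | starting material
20 | 5-oxo-2-{(R)-[(3R)-5-oxooxolan-3-yl][2,4,6-tris(benzyloxy)phenyl]methyl}hexanal (C2 epimers) | O=C1C[C@H]([C@@H](c2c(OCc3ccccc3)cc(OCc3ccccc3)cc2OCc2ccccc2)C(C=O)CCC(C)=O)CO1 | intermediate (not isolated)
21 | (4R)-4-{(R)-(2-hydroxy-4-oxocyclohexyl)[2,4,6-tris(benzyloxy)phenyl]methyl}oxolan-2-one (ring epimers) | O=C1C[C@H]([C@@H](c2c(OCc3ccccc3)cc(OCc3ccccc3)cc2OCc2ccccc2)C2CCC(=O)CC2O)CO1 | intermediate (not isolated)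
22 | (4R)-4-{(S)-(4-oxocyclohex-2-en-1-yl)[2,4,6-tris(benzyloxy)phenyl]methyl}oxolan-2-one (epimers at the cyclohexenyl carbon) | O=C1C[C@H]([C@@H](c2c(OCc3ccccc3)cc(OCc3ccccc3)cc2OCc2ccccc2)C2C=CC(=O)CC2)CO1 | intermediate
23 | (4R)-4-{(S)-(4-oxocyclohexa-2,5-dien-1-yl)[2,4,6-tris(benzyloxy)phenyl]methyl}oxolan-2-one | O=C1C[C@H]([C@@H](c2c(OCc3ccccc3)cc(OCc3ccccc3)cc2OCc2ccccc2)C2C=CC(=O)C=C2)CO1 | intermediate (not isolated)
24 | (4R)-4-{(R)-(4-hydroxyphenyl)[2,4,6-tris(benzyloxy)phenyl]methyl}oxolan-2-one | O=C1C[C@H]([C@@H](c2c(OCc3ccccc3)cc(OCc3ccccc3)cc2OCc2ccccc2)c2ccc(O)cc2)CO1 | intermediate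
25 | (4R)-4-{(R)-[4-(benzyloxy)phenyl][2,4,6-tris(benzyloxy)phenyl]methyl}oxolan-2-one | O=C1C[C@H]([C@@H](c2c(OCc3ccccc3)cc(OCc3ccccc3)cc2OCc2ccccc2)c2ccc(OCc3ccccc3)cc2)CO1 | intermediate
26 | 4-(benzyloxy)benzyl bromide | BrCc1ccc(OCc2ccccc2)cc1 | starting material
27 | lithium enolate of 25 (C1' and C2' unchanged) | [Li]OC1=C[C@H]([C@@H](c2c(OCc3ccccc3)cc(OCc3ccccc3)cc2OCc2ccccc2)c2ccc(OCc3ccccc3)cc2)CO1 | intermediate (not isolated)
28 | (3S,4S)-3-[4-(benzyloxy)benzyl]-4-{(R)-[4-(benzyloxy)phenyl][2,4,6-tris(benzyloxy)phenyl]methyl}oxolan-2-one | O=C1[C@@H](Cc2ccc(OCc3ccccc3)cc2)[C@H]([C@@H](c2c(OCc3ccccc3)cc(OCc3ccccc3)cc2OCc2ccccc2)c2ccc(OCc3ccccc3)cc2)CO1 | intermediate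
29 | (2S,3S)-2-[4-(benzyloxy)benzyl]-3-{(R)-[4-(benzyloxy)phenyl][2,4,6-tris(benzyloxy)phenyl]methyl}butane-1,4-diol | OC[C@@H](Cc1ccc(OCc2ccccc2)cc1)[C@@H](CO)[C@@H](c1c(OCc2ccccc2)cc(OCc2ccccc2)cc1OCc1ccccc1)c1ccc(OCc2ccccc2)cc1 | intermediate
30 | (2S,3S)-2-[4-(benzyloxy)benzyl]-3-{(R)-[4-(benzyloxy)phenyl][2,4,6-tris(benzyloxy)phenyl]methyl}butane-1,4-diyl dimethanesulfonate | CS(=O)(=O)OC[C@@H](Cc1ccc(OCc2ccccc2)cc1)[C@@H](COS(C)(=O)=O)[C@@H](c1c(OCc2ccccc2)cc(OCc2ccccc2)cc1OCc1ccccc1)c1ccc(OCc2ccccc2)cc1 | intermediate
31 | 1,3,5-tris(benzyloxy)-2-{(1R,2R,3S)-1,4-bis[4-(benzyloxy)phenyl]-2,3-dimethylbutyl}benzene | c1c(OCc2ccccc2)cc(OCc2ccccc2)c([C@@H](c2ccc(OCc3ccccc3)cc2)[C@H](C)[C@@H](C)Cc2ccc(OCc3ccccc3)cc2)c1OCc1ccccc1 | intermediate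
32 | 3-(4-methoxyphenyl)propanoic acid | COc1ccc(CCC(=O)O)cc1 | starting material
33 | 3-(4-methoxyphenyl)propanoic trifluoroacetic anhydride | COc1ccc(CCC(=O)OC(=O)C(F)(F)F)cc1 | intermediate (not isolated)
34 | 1-[2,4,6-tris(benzyloxy)-3-{(1R,2R,3S)-1,4-bis[4-(benzyloxy)phenyl]-2,3-dimethylbutyl}phenyl]-3-(4-methoxyphenyl)propan-1-one | COc1ccc(CCC(=O)c2c(OCc3ccccc3)cc(OCc3ccccc3)c([C@@H](c3ccc(OCc4ccccc4)cc3)[C@H](C)[C@@H](C)Cc3ccc(OCc4ccccc4)cc3)c2OCc2ccccc2)cc1 | intermediate
35 | 1-{2,4,6-trihydroxy-3-[(1R,2R,3S)-1,4-bis(4-hydroxyphenyl)-2,3-dimethylbutyl]phenyl}-3-(4-methoxyphenyl)propan-1-one | COc1ccc(CCC(=O)c2c(O)cc(O)c([C@@H](c3ccc(O)cc3)[C@H](C)[C@@H](C)Cc3ccc(O)cc3)c2O)cc1 | target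

## Step count and least certain steps

Total step count: 18. Longest linear sequence: 18 (1 to 35; 4, 13, 19, 26 and 32 enter as purchased reactants).

**Step 5 (key step).** The most likely failure is poor binding or slow turnover, because an aryl group with two ortho benzyloxy substituents may not fit the acyl pocket and the diester is poorly soluble; weak discrimination between the enantiotopic arms is the second risk. A reversed sense is not a failure, since reduction of the ester arm with LiBH4 in place of the acid arm leads to the same 12. Fallback (non-enzymatic desymmetrisation of the anhydride): it sets out from 8. Heating 8 with acetic anhydride should give 4-[2,4,6-tris(benzyloxy)phenyl]oxane-2,6-dione F1. Methanolysis of F1 in methyl tert-butyl ether with a catalytic quinine- or quinidine-derived bifunctional sulfonamide, the pseudo-enantiomer being chosen to open the appropriate carbonyl, should return to the route at 10.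

**Step 2.** The sequence may stall after the Knoevenagel stage, because conjugate addition to a benzylidene that is electron-rich and doubly ortho-substituted is slow and reversible. Fallback (stepwise, with a much stronger acceptor): it sets out from 3. Condensation with Meldrum's acid should give 2,2-dimethyl-5-[2,4,6-tris(benzyloxy)benzylidene]-1,3-dioxane-4,6-dione F2. Mukaiyama–Michael addition of 1-methoxy-1-(trimethylsilyloxy)ethene should give methyl 3-(2,2-dimethyl-4,6-dioxo-1,3-dioxan-5-yl)-3-[2,4,6-tris(benzyloxy)phenyl]propanoate F3. Heating F3 in methanol–pyridine (ring opening and decarboxylation) should come back at 9, bypassing 7 and 8.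

**Step 7.** Facial selectivity in the alkylation of 14 may be insufficient, or proton transfer between product and enolate may lead to dialkylation. Fallback (auxiliary control in place of ring control): it sets out from 11, which is silylated instead of lactonised.
- TBSCl and imidazole should give methyl (3S)-5-[(tert-butyldimethylsilyl)oxy]-3-[2,4,6-tris(benzyloxy)phenyl]pentanoate F4.
- LiOH should give (3S)-5-[(tert-butyldimethylsilyl)oxy]-3-[2,4,6-tris(benzyloxy)phenyl]pentanoic acid F5.
- Pivaloyl chloride, Et3N, LiCl and (R)-4-benzyl-1,3-oxazolidin-2-one should give (4R)-4-benzyl-3-{(3S)-5-[(tert-butyldimethylsilyl)oxy]-3-[2,4,6-tris(benzyloxy)phenyl]pentanoyl}-1,3-oxazolidin-2-one F6.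
- NaN(SiMe3)2 and 13 should give, anti to the benzyl group of the auxiliary, tert-butyl (3R,4S)-3-{[(4R)-4-benzyl-2-oxo-1,3-oxazolidin-3-yl]carbonyl}-6-[(tert-butyldimethylsilyl)oxy]-4-[2,4,6-tris(benzyloxy)phenyl]hexanoate F7.
- LiBH4 should give tert-butyl (3R,4S)-6-[(tert-butyldimethylsilyl)oxy]-3-(hydroxymethyl)-4-[2,4,6-tris(benzyloxy)phenyl]hexanoate F8.
- TsOH in methanol–CH2Cl2 (desilylation and lactonisation) should come back at 17.

**Step 10.** Catalytic enamine formation and Michael addition may stall at the β-branched, crowded aldehyde while 19 polymerises. Fallback (stoichiometric, pre-formed nucleophile; Stork enamine annulation): it sets out from 18. Condensation with pyrrolidine over molecular sieves should give (4R)-4-{(1S,2E)-3-(pyrrolidin-1-yl)-1-[2,4,6-tris(benzyloxy)phenyl]prop-2-en-1-yl}oxolan-2-one F9. F9 is heated with 19 and then hydrolysed and cyclised in aqueous acetic acid–sodium acetate, coming back at 22.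

**Step 16.** Hydride may attack at sulfur and regenerate an alkoxide, which closes onto the neighbouring sulfonate to a tetrahydrofuran; displacement at the two β-branched carbons may also be slow. Fallback (halide displacement, then radical reduction): it sets out from 30. NaI in refluxing acetone should give (2S,3S)-2-[4-(benzyloxy)benzyl]-3-{(R)-[4-(benzyloxy)phenyl][2,4,6-tris(benzyloxy)phenyl]methyl}-1,4-diiodobutane F10. Bu3SnH with azobisisobutyronitrile in toluene at 80 °C should come back at 31.

**Step 17.** Benzyl groups may be lost or migrate in the acidic medium, and attack between two benzyloxy groups may be slow. Fallback (polarity reversal: ring A as the nucleophilic organolithium): it sets out from 31. One equivalent of N-bromosuccinimide at −20 °C should give 1,3,5-tris(benzyloxy)-2-{(1R,2R,3S)-1,4-bis[4-(benzyloxy)phenyl]-2,3-dimethylbutyl}-4-bromobenzene F11. Bromine–lithium exchange with n-BuLi at −78 °C and addition of N-methoxy-3-(4-methoxyphenyl)-N-methylpropanamide F12 (from 32, carbonyldiimidazole and N,O-dimethylhydroxylamine hydrochloride) should come back at 34.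

## Further compounds

F1 | step 5 | 4-[2,4,6-tris(benzyloxy)phenyl]oxane-2,6-dione | O=C1CC(c2c(OCc3ccccc3)cc(OCc3ccccc3)cc2OCc2ccccc2)CC(=O)O1
F2 | step 2 | 2,2-dimethyl-5-[2,4,6-tris(benzyloxy)benzylidene]-1,3-dioxane-4,6-dione | CC1(C)OC(=O)C(=Cc2c(OCc3ccccc3)cc(OCc3ccccc3)cc2OCc2ccccc2)C(=O)O1
F3 | step 2 | methyl 3-(2,2-dimethyl-4,6-dioxo-1,3-dioxan-5-yl)-3-[2,4,6-tris(benzyloxy)phenyl]propanoate (racemic) | COC(=O)CC(c1c(OCc2ccccc2)cc(OCc2ccccc2)cc1OCc1ccccc1)C1C(=O)OC(C)(C)OC1=O
F4 | step 7 | methyl (3S)-5-[(tert-butyldimethylsilyl)oxy]-3-[2,4,6-tris(benzyloxy)phenyl]pentanoate | COC(=O)C[C@H](CCO[Si](C)(C)C(C)(C)C)c1c(OCc2ccccc2)cc(OCc2ccccc2)cc1OCc1ccccc1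
F5 | step 7 | (3S)-5-[(tert-butyldimethylsilyl)oxy]-3-[2,4,6-tris(benzyloxy)phenyl]pentanoic acid | OC(=O)C[C@H](CCO[Si](C)(C)C(C)(C)C)c1c(OCc2ccccc2)cc(OCc2ccccc2)cc1OCc1ccccc1
F6 | step 7 | (4R)-4-benzyl-3-{(3S)-5-[(tert-butyldimethylsilyl)oxy]-3-[2,4,6-tris(benzyloxy)phenyl]pentanoyl}-1,3-oxazolidin-2-one | O=C1OC[C@@H](Cc2ccccc2)N1C(=O)C[C@H](CCO[Si](C)(C)C(C)(C)C)c1c(OCc2ccccc2)cc(OCc2ccccc2)cc1OCc1ccccc1
F7 | step 7 | tert-butyl (3R,4S)-3-{[(4R)-4-benzyl-2-oxo-1,3-oxazolidin-3-yl]carbonyl}-6-[(tert-butyldimethylsilyl)oxy]-4-[2,4,6-tris(benzyloxy)phenyl]hexanoate | O=C1OC[C@@H](Cc2ccccc2)N1C(=O)[C@H](CC(=O)OC(C)(C)C)[C@H](CCO[Si](C)(C)C(C)(C)C)c1c(OCc2ccccc2)cc(OCc2ccccc2)cc1OCc1ccccc1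
F8 | step 7 | tert-butyl (3R,4S)-6-[(tert-butyldimethylsilyl)oxy]-3-(hydroxymethyl)-4-[2,4,6-tris(benzyloxy)phenyl]hexanoate | OC[C@H](CC(=O)OC(C)(C)C)[C@H](CCO[Si](C)(C)C(C)(C)C)c1c(OCc2ccccc2)cc(OCc2ccccc2)cc1OCc1ccccc1
F9 | step 10 | (4R)-4-{(1S,2E)-3-(pyrrolidin-1-yl)-1-[2,4,6-tris(benzyloxy)phenyl]prop-2-en-1-yl}oxolan-2-one | O=C1C[C@H]([C@@H](c2c(OCc3ccccc3)cc(OCc3ccccc3)cc2OCc2ccccc2)/C=C/N2CCCC2)CO1
F10 | step 16 | (2S,3S)-2-[4-(benzyloxy)benzyl]-3-{(R)-[4-(benzyloxy)phenyl][2,4,6-tris(benzyloxy)phenyl]methyl}-1,4-diiodobutane | IC[C@@H](Cc1ccc(OCc2ccccc2)cc1)[C@@H](CI)[C@@H](c1c(OCc2ccccc2)cc(OCc2ccccc2)cc1OCc1ccccc1)c1ccc(OCc2ccccc2)cc1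
F11 | step 17 | 1,3,5-tris(benzyloxy)-2-{(1R,2R,3S)-1,4-bis[4-(benzyloxy)phenyl]-2,3-dimethylbutyl}-4-bromobenzene | Brc1c(OCc2ccccc2)cc(OCc2ccccc2)c([C@@H](c2ccc(OCc3ccccc3)cc2)[C@H](C)[C@@H](C)Cc2ccc(OCc3ccccc3)cc2)c1OCc1ccccc1
F12 | step 17 | N-methoxy-3-(4-methoxyphenyl)-N-methylpropanamide | COc1ccc(CCC(=O)N(C)OC)cc1
A1 | alternative 1 | triisopropyl{[(3R,4R,5S)-3,6-bis[4-(benzyloxy)phenyl]-4,5-dimethylhex-1-yn-1-yl]oxy}silane | CC(C)[Si](OC#C[C@@H](c1ccc(OCc2ccccc2)cc1)[C@H](C)[C@@H](C)Cc1ccc(OCc2ccccc2)cc1)(C(C)C)C(C)C
A2 | alternative 1 | 3-ethoxycyclobut-2-en-1-one | CCOC1=CC(=O)C1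
A3 | alternative 1 | 2-{(1R,2R,3S)-1,4-bis[4-(benzyloxy)phenyl]-2,3-dimethylbutyl}-5-ethoxy-3-[(triisopropylsilyl)oxy]phenol | CCOc1cc(O)c([C@@H](c2ccc(OCc3ccccc3)cc2)[C@H](C)[C@@H](C)Cc2ccc(OCc3ccccc3)cc2)c(O[Si](C(C)C)(C(C)C)C(C)C)c1
A4 | alternative 2 | 5,7-bis(benzyloxy)-4-[4-(benzyloxy)phenyl]-2H-chromen-2-one | O=C1C=C(c2ccc(OCc3ccccc3)cc2)c2c(OCc3ccccc3)cc(OCc3ccccc3)cc2O1
A5 | alternative 2 | (3S,4R)-5,7-bis(benzyloxy)-4-[4-(benzyloxy)phenyl]-3-methylchroman-2-one | O=C1Oc2cc(OCc3ccccc3)cc(OCc3ccccc3)c2[C@@H](c2ccc(OCc3ccccc3)cc2)[C@@H]1C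
A6 | alternative 3 | (4R)-4-{(R)-[4-(benzyloxy)phenyl][2,4,6-tris(benzyloxy)phenyl]methyl}oxolan-2-one (identical with 25) | O=C1C[C@H]([C@@H](c2c(OCc3ccccc3)cc(OCc3ccccc3)cc2OCc2ccccc2)c2ccc(OCc3ccccc3)cc2)CO1
A7 | alternative 3 | (3S,4S)-3-[4-(benzyloxy)benzyl]-4-{(R)-[4-(benzyloxy)phenyl][2,4,6-tris(benzyloxy)phenyl]methyl}oxolan-2-one (identical with 28) | C(c1ccccc1)Oc1cc(OCc2ccccc2)c([C@@H](c2ccc(OCc3ccccc3)cc2)[C@@H]2COC(=O)[C@H]2Cc2ccc(OCc3ccccc3)cc2)c(OCc2ccccc2)c1
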